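## The problem

Target 20 is 7-hydroxy-3,5,6,8-tetramethoxy-2-(4-methoxyphenyl)-4H-chromen-4-one, a flavone with ring A (benzo), ring C (pyranone) and ring B (the 4-methoxyphenyl group on C2). Every carbon of ring A is substituted: oxygen on C5, C6, C7 and C8, the ring oxygen O1 on C8a and the C4 carbonyl on C4a. There is no stereocentre, so the task is one of regiochemistry only: six oxygens must be placed, and exactly one of them, on C7 between two methoxy groups, must end as a free hydroxyl. That hydroxyl cannot be freed by selective demethylation, because Lewis acids cleave the C5 methoxy group peri to the carbonyl first; it has to travel under a group that leaves under neutral conditions. The pyranone opens with hot hydroxide and the electron-rich ring A is easily over-oxidised, which limits the late steps. Building a hexasubstituted benzene by successive electrophilic substitutions is long and ambiguous, so ring C is best fused onto a ring A that still has open positions. The enabling feature is that O1 (on C8a) and the acyl carbon C4 (on C4a) are ortho neighbours on ring A, the pattern that a C4a≡C8a aryne gives on 1,2-difunctionalisation. The C5 methoxy group next to C4a polarises that aryne so that oxygen goes to C8a and carbon to C4a, and the C3–H of ring C and the C8–H of ring A remain as handles for the last two methoxy groups.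

## Retrosynthesis

**C8–OMe.** The C8–O bond of 20 is cut first, back to the 8-iodide 19 and then to the C8–H compound 18. C8 has to be unsubstituted when the aryne is used, since an alkoxy group there would flank the second aryne carbon and cancel the bias exerted by the C5 methoxy group. In 18, C8 is the only C–H of ring A and lies ortho to the free 7-hydroxyl and to O1, so iodination has one place to go. The forward steps must iodinate without touching ring B and then exchange iodide for methoxide next to a free phenol.

**C7–OH and C3–OMe.** Phenol 18 comes from benzyl ether 17 by hydrogenolysis, 17 from flavonol 16 by O-methylation, and 16 from the C3–H flavone 14 by forming the C3–O bond. The order is fixed: the 3-hydroxyl must be methylated while the 7-oxygen is still masked. The C3 oxygen cannot come in with the three-carbon unit, because C3 is an alkyne carbon in the precursor. The flavone C3–H is the one position that LiN(i-Pr)2 metalates, so lithiation, borylation and oxidation should place the oxygen there. Benzyl is chosen because it survives fluoride, amide base at −78 °C and carbonate, and leaves without acid.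

**Ring C (key disconnection).** Flavone 14 is cut at C8a–O1, C4a–C4 and O1–C2, giving silyl triflate 10 and 3-(4-methoxyphenyl)propiolic acid 12. A classical acylation or Baker–Venkataraman route would need a 2-hydroxyacetophenone that already carries the full ring A pattern. The aryne cut asks only for a benzene with four substituents and installs the ortho O/acyl pair in one operation, with the acid supplying C4, C3, C2 and ring B in one piece. The forward reaction must deliver oxygen to C8a and carbon to C4a, transfer the acyl group before the aryl anion is protonated, and close ring C in the 6-endo mode.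

**Acid 12.** The C–CO2H bond is cut to give 4-ethynylanisole 11; carboxylation of its acetylide is routine.

**Silyl triflate 10.** The C–Si and O–S bonds are cut back to ortho-bromophenol 7, through silyl ether 8 and silylphenoxide 9. This is the usual entry to ortho-silylaryl triflates and needs only a bromine ortho to a phenol. Bromophenol 7 comes from phenol 6, whose only open ortho position is the required one.

**Phenol 6.** The C–O bond of the phenol is traced to an aldehyde carbon: Baeyer–Villiger oxidation of 4 through formate 5. Aldehyde 4 comes by methylation of 3, and 3 by selective benzylation of 2,3,4-trihydroxybenzaldehyde 1 with benzyl bromide 2. This fixes all four oxygens of the ring A fragment from a starting material that already has them in place. Introducing the formyl group by electrophilic formylation of a ring carrying only the three ethers was set aside, because the two positions para to the outer ethers are electronically almost equal.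

## Roads not taken

**Alternative 1:** C4a–C4 and C3–C4 are cut, with C4 coming from a carbonylation. The fully substituted iodoarene A2 and the α-methoxy ketone A3 would be joined under zerovalent palladium in a carbonylative α-arylation to give the open 1,3-diketone A1; no ring closes in that step.
- Merits: all ring A oxygens and the C3 methoxy group are in place beforehand, and one acid treatment of A1 should remove both methoxymethyl groups and cyclodehydrate to 20. The endgame is thus one step against five in the chosen plan, which is a clear advantage.
- Weak points: A2 is a hexasubstituted benzene with three kinds of ether in a fixed order, and it is much longer to make than 10. Both positions ortho to iodine carry alkoxy groups, so carbonyl insertion and attack of the hindered α-alkoxy enolate on the acyl palladium are slowed, and direct arylation or reduction can compete.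
- Comparison: the chosen plan sets against the short endgame a ring A fragment with only four substituents, reached in five unambiguous steps, and a key step that forms ring C itself.

**Alternative 2:** the C8–C8a bond is cut, so that ring A is built from a squarate. Thermolysis of the pyranonyl cyclobutenone A5 would open the four-membered ring to a dienylketene, which closes C8–C8a by 6π electrocyclisation and tautomerises to the 8-hydroxy flavone A4.
- Merits: the hexasubstituted ring is made without any aromatic substitution, and O7 (tert-butyl) and O8 (free) are differentiated by construction. Methylation and acid cleavage of the tert-butyl ether would finish 20 in two steps. In differentiating O7 from O8 it is better than the chosen plan.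
- Weak points: A5 requires a metalated 4-pyranone, itself a Michael acceptor, to add to one of two nearly equivalent carbonyls of an unsymmetrical squarate, and this regiochemistry decides the C6/C7 pattern. The tertiary alkoxide must then be methylated, and the pyranone with ring B and the C3 methoxy group needs its own synthesis.
- Comparison: the chosen plan pays with two late C–H oxygenations but rests on fragments of routine access and a precursor class of known behaviour.

**Alternative 3:** C3–C4 and C8a–O1 are cut. The lithium enolate of A3 would be C-acylated by the 2-bromobenzoyl chloride A7, and the diketone enolate oxygen would then displace bromide under copper iodide (CuI) to close ring C, giving A6 in one flask; hydrogenolysis would give 20.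
- Merits: fully convergent, every oxygen in place, one step after the key step, and no late C–H functionalisation. On these counts it is better than the chosen plan.
- Weak points: A7 is again a hexasubstituted benzene (bromine, acyl chloride and four ethers) and needs a long linear preparation. The acyl chloride is flanked by bromine and a methoxy group, so O-acylation competes and the acidic diketone consumes a second equivalent of enolate. The copper step must form an aryl–oxygen bond at a doubly flanked carbon.
- Comparison: the chosen plan sets against this the easy access to 10 and 12, and the fact that its two late oxygens go to positions the flavone itself directs: C3 by lithiation, and C8 as the only ring A C–H beside the free phenol.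

Key step: step 7

Remark on the chemistry: flavone numbering (O1, C2–C4, C4a, C5–C8, C8a) is used for all chromenones; the target has no stereocentre, so no configuration has to be set.

## Route

Step 1
Reactants: 1 2,3,4-trihydroxybenzaldehyde; 2 benzyl bromide
Product: 3 4-(benzyloxy)-2,3-dihydroxybenzaldehyde
Conditions: NaHCO3, NaI (cat.), DMF, 40 °C
Reagents that add atoms: none
Why: Williamson etherification under a weak base; the 4-hydroxyl, para to the formyl group, is the most acidic, the 2-hydroxyl is held in a hydrogen bond to the carbonyl and the 3-hydroxyl is not conjugated with it, so one equivalent of 2 should alkylate O4 alone.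

Step 2
Reactants: 3 4-(benzyloxy)-2,3-dihydroxybenzaldehyde
Product: 4 4-(benzyloxy)-2,3-dimethoxybenzaldehyde
Conditions: MeI, K2CO3, DMF, rt to 50 °C
Reagents that add atoms: iodomethane, CI
Why: Exhaustive Williamson O-methylation of the two remaining phenols; carbonate and gentle warming overcome the hydrogen bond of the 2-hydroxyl, and the aldehyde and benzyl ether are inert.

Step 3
Reactants: 4 4-(benzyloxy)-2,3-dimethoxybenzaldehyde
Product: 6 4-(benzyloxy)-2,3-dimethoxyphenol, via aryl formate 5 (not isolated)
Conditions: mCPBA, CH2Cl2, 0 °C to rt; aq. NaHCO3 wash; K2CO3 (cat.), MeOH, rt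
Reagents that add atoms: meta-chloroperoxybenzoic acid, O=C(OO)c1cccc(Cl)c1
Why: Baeyer–Villiger (Dakin-type) oxidation; the aryl group with ortho and para alkoxy donors migrates in preference to hydride to give formate 5, which is methanolysed to the phenol, so the former aldehyde carbon fixes the place of the fourth oxygen without any regiochemical choice.

Step 4
Reactants: 6 4-(benzyloxy)-2,3-dimethoxyphenol
Product: 7 4-(benzyloxy)-6-bromo-2,3-dimethoxyphenol
Conditions: NBS, i-Pr2NH (cat.), CH2Cl2, −78 to 0 °C
Reagents that add atoms: N-bromosuccinimide, O=C1CCC(=O)N1Br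
Why: Amine-mediated ortho-bromination of a phenol (electrophilic aromatic substitution); the free hydroxyl activates more strongly than the ethers, C6 is its only open ortho position and is also para to the C3 methoxy group, and cold anhydrous conditions should suppress oxidation to a quinone.

Step 5
Reactants: 7 4-(benzyloxy)-6-bromo-2,3-dimethoxyphenol
Product: 10 4-(benzyloxy)-2,3-dimethoxy-6-(trimethylsilyl)phenyl trifluoromethanesulfonate, via aryl trimethylsilyl ether 8 (not isolated), via lithium 2-silylphenoxide 9 (not isolated)
Conditions: HMDS, THF, 70 °C, then removal of volatiles; n-BuLi, THF, −78 °C; Tf2O, −78 °C to rt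
Reagents that add atoms: hexamethyldisilazane, C[Si](C)(C)N[Si](C)(C)C; trifluoromethanesulfonic anhydride, O=S(=O)(OS(=O)(=O)C(F)(F)F)C(F)(F)F
Why: Standard telescoped route to ortho-silylaryl triflates; O-silylation, bromine–lithium exchange and retro-Brook 1,3-shift of silicon from oxygen to carbon give phenoxide 9, which is triflated in the same flask, and the exchange at −78 °C is far faster than any metalation of the benzyl ether.

Step 6
Reactants: 11 4-ethynylanisole
Product: 12 3-(4-methoxyphenyl)propiolic acid
Conditions: n-BuLi, THF, −78 °C; CO2, −78 °C to rt; aq. HCl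
Reagents that add atoms: carbon dioxide, O=C=O
Why: Carboxylation of a lithium acetylide; the terminal alkyne is the only acidic site and the acid is obtained on acidification.

Step 7
Reactants: 10 4-(benzyloxy)-2,3-dimethoxy-6-(trimethylsilyl)phenyl trifluoromethanesulfonate; 12 3-(4-methoxyphenyl)propiolic acid
Product: 14 7-(benzyloxy)-5,6-dimethoxy-2-(4-methoxyphenyl)-4H-chromen-4-one, via ortho-hydroxyaryl ynone 13 (not isolated)
Conditions: CsF (4 equiv), THF, 125 °C, sealed tube
Reagents that add atoms: none
Why: Fluoride attack on silicon with loss of triflate should release the ring A aryne C4a≡C8a; the cesium carboxylate of 12 adds through oxygen to C8a, and the aryl anion at C4a attacks the ester carbonyl through a four-membered ring that opens to the ortho-acyl phenoxide of 13. The closest known reaction type is the fluoride-induced insertion of arynes into the C–O bond of carboxylic acids to give ortho-hydroxyaryl ketones in hot THF, with its tandem extension to chromones and flavones when the acid carries an allene or alkyne. Ring C then closes by 6-endo-dig oxa-Michael addition of the phenoxide to the β-carbon of the ynone, which gives a stabilised allenolate; the 5-exo-dig mode would give an unstabilised vinyl anion and is reversible in an aprotic medium. No stereocentre is formed. The step needs oxygen at C8a and the acyl carbon at C4a, and the C5 methoxy group secures this: its inductive pull stabilises negative charge at the adjacent C4a and distorts the aryne so that the nucleophile attacks the remote carbon C8a. The C6 and C7 ethers are meta or para to the aryne carbons and weigh little, and C8 is left as C–H so that no second flanking alkoxy group opposes the bias. Acyl transfer before protonation of the aryl anion is favoured by working with the carboxylate under excess CsF, so that little free acid is present.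

Step 8
Reactants: 14 7-(benzyloxy)-5,6-dimethoxy-2-(4-methoxyphenyl)-4H-chromen-4-one
Product: 16 7-(benzyloxy)-3-hydroxy-5,6-dimethoxy-2-(4-methoxyphenyl)-4H-chromen-4-one, via flavon-3-yl dimethyl boronate 15 (not isolated)
Conditions: LiN(i-Pr)2 (LDA), THF, −78 °C; B(OMe)3, −78 to 0 °C; H2O2 (30% aq.), AcOH, 0 °C to rt
Reagents that add atoms: hydrogen peroxide, OO
Why: Lithiation–borylation–oxidation; flavones are deprotonated by the hindered amide at the vinylic C3 next to the carbonyl, the 3-lithio species is trapped as boronate 15, and oxidative 1,2-shift from boron to oxygen gives the flavonol, while the benzyl ether and the aryl C–H bonds are not touched at −78 °C.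

Step 9
Reactants: 16 7-(benzyloxy)-3-hydroxy-5,6-dimethoxy-2-(4-methoxyphenyl)-4H-chromen-4-one
Product: 17 7-(benzyloxy)-3,5,6-trimethoxy-2-(4-methoxyphenyl)-4H-chromen-4-one
Conditions: MeI, K2CO3, acetone, 56 °C
Reagents that add atoms: iodomethane, CI
Why: Williamson O-methylation of the enolic 3-hydroxyl, the only free hydroxyl at this stage, which is why it is done before the 7-oxygen is unmasked.

Step 10
Reactants: 17 7-(benzyloxy)-3,5,6-trimethoxy-2-(4-methoxyphenyl)-4H-chromen-4-one
Product: 18 7-hydroxy-3,5,6-trimethoxy-2-(4-methoxyphenyl)-4H-chromen-4-one
Conditions: H2 (1 atm), Pd/C (10% palladium on carbon), EtOAc–MeOH, rt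
Reagents that add atoms: none
Why: Catalytic hydrogenolysis of a benzyl aryl ether under neutral conditions; the tetrasubstituted, conjugated C2=C3 bond of the flavone is not reduced at atmospheric pressure, and no halogen is yet present.

Step 11
Reactants: 18 7-hydroxy-3,5,6-trimethoxy-2-(4-methoxyphenyl)-4H-chromen-4-one
Product: 19 7-hydroxy-8-iodo-3,5,6-trimethoxy-2-(4-methoxyphenyl)-4H-chromen-4-one
Conditions: NIS (1.05 equiv), DMF, 0 °C to rt
Reagents that add atoms: N-iodosuccinimide, O=C1CCC(=O)N1I
Why: Electrophilic aromatic iodination; C8 is the only C–H of ring A and lies ortho to the free 7-hydroxyl and to O1, C3 is blocked by its methoxy group, and ring B is deactivated by conjugation with the pyranone, so one equivalent should iodinate C8 alone.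

Step 12
Reactants: 19 7-hydroxy-8-iodo-3,5,6-trimethoxy-2-(4-methoxyphenyl)-4H-chromen-4-one
Product: 20 7-hydroxy-3,5,6,8-tetramethoxy-2-(4-methoxyphenyl)-4H-chromen-4-one
Conditions: NaOMe, CuBr, MeOH–DMF, 110 °C; aq. HCl work-up
Reagents that add atoms: sodium methoxide, [Na+].[O-]C
Why: Ullmann-type methoxylation in which monovalent copper from CuBr exchanges the aryl iodide for methoxide; the neighbouring phenoxide is tolerated, as in the known conversions of ortho-halophenols and of 8-halo-7-hydroxyflavones into their methoxy compounds, and acidification returns the free 7-hydroxyl.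

## Compound list

1 | 2,3,4-trihydroxybenzaldehyde | O=Cc1ccc(O)c(O)c1O | starting material
2 | benzyl bromide | BrCc1ccccc1 | starting material
3 | 4-(benzyloxy)-2,3-dihydroxybenzaldehyde | O=Cc1ccc(OCc2ccccc2)c(O)c1O | intermediate
4 | 4-(benzyloxy)-2,3-dimethoxybenzaldehyde | O=Cc1ccc(OCc2ccccc2)c(OC)c1OC | intermediate
5 | 4-(benzyloxy)-2,3-dimethoxyphenyl formate | O=COc1ccc(OCc2ccccc2)c(OC)c1OC | intermediate
6 | 4-(benzyloxy)-2,3-dimethoxyphenol | Oc1ccc(OCc2ccccc2)c(OC)c1OC | intermediate
7 | 4-(benzyloxy)-6-bromo-2,3-dimethoxyphenol | Oc1c(Br)cc(OCc2ccccc2)c(OC)c1OC | intermediate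
8 | [4-(benzyloxy)-6-bromo-2,3-dimethoxyphenoxy]trimethylsilane | C[Si](C)(C)Oc1c(Br)cc(OCc2ccccc2)c(OC)c1OC | intermediate
9 | lithium 4-(benzyloxy)-2,3-dimethoxy-6-(trimethylsilyl)phenoxide | [Li+].[O-]c1c([Si](C)(C)C)cc(OCc2ccccc2)c(OC)c1OC | intermediate
10 | 4-(benzyloxy)-2,3-dimethoxy-6-(trimethylsilyl)phenyl trifluoromethanesulfonate | C[Si](C)(C)c1cc(OCc2ccccc2)c(OC)c(OC)c1OS(=O)(=O)C(F)(F)F | intermediate
11 | 4-ethynylanisole | C#Cc1ccc(OC)cc1 | starting material
12 | 3-(4-methoxyphenyl)propiolic acid | COc1ccc(C#CC(=O)O)cc1 | intermediate
13 | 1-[4-(benzyloxy)-6-hydroxy-2,3-dimethoxyphenyl]-3-(4-methoxyphenyl)prop-2-yn-1-one | COc1ccc(C#CC(=O)c2c(O)cc(OCc3ccccc3)c(OC)c2OC)cc1 | intermediate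
14 | 7-(benzyloxy)-5,6-dimethoxy-2-(4-methoxyphenyl)-4H-chromen-4-one | COc1ccc(-c2cc(=O)c3c(OC)c(OC)c(OCc4ccccc4)cc3o2)cc1 | intermediate
15 | dimethyl [7-(benzyloxy)-5,6-dimethoxy-2-(4-methoxyphenyl)-4-oxo-4H-chromen-3-yl]boronate | COB(OC)c1c(-c2ccc(OC)cc2)oc2cc(OCc3ccccc3)c(OC)c(OC)c2c1=O | intermediate
16 | 7-(benzyloxy)-3-hydroxy-5,6-dimethoxy-2-(4-methoxyphenyl)-4H-chromen-4-one | COc1ccc(-c2oc3cc(OCc4ccccc4)c(OC)c(OC)c3c(=O)c2O)cc1 | intermediate
17 | 7-(benzyloxy)-3,5,6-trimethoxy-2-(4-methoxyphenyl)-4H-chromen-4-one | COc1ccc(-c2oc3cc(OCc4ccccc4)c(OC)c(OC)c3c(=O)c2OC)cc1 | intermediate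
18 | 7-hydroxy-3,5,6-trimethoxy-2-(4-methoxyphenyl)-4H-chromen-4-one | COc1ccc(-c2oc3cc(O)c(OC)c(OC)c3c(=O)c2OC)cc1 | intermediate
19 | 7-hydroxy-8-iodo-3,5,6-trimethoxy-2-(4-methoxyphenyl)-4H-chromen-4-one | COc1ccc(-c2oc3c(I)c(O)c(OC)c(OC)c3c(=O)c2OC)cc1 | intermediate
20 | 7-hydroxy-3,5,6,8-tetramethoxy-2-(4-methoxyphenyl)-4H-chromen-4-one | COc1ccc(-c2oc3c(OC)c(O)c(OC)c(OC)c3c(=O)c2OC)cc1 | target

## Step count and risks

Total step count: 12 (five steps to 10, one to 12, the key step, five after it).
Longest linear sequence: 11 steps (steps 1–5 and 7–12).

**Step 7 (key step).** The aryl anion at C4a may be protonated by free acid before the acyl shift, which would stop the sequence at simple O-arylation. At 125 °C the propiolate may also lose carbon dioxide or take up fluoride at the triple bond, and some 5-exo closure cannot be excluded. The fallback sets out from 10 and supplies C4 separately: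
- The aryne is generated with CsF in DMF, where it inserts into the formamide C=O bond with the same regiochemical bias; aqueous work-up should give 4-(benzyloxy)-6-hydroxy-2,3-dimethoxybenzaldehyde F1.
- Addition of an excess of the lithium acetylide of 11 (n-BuLi, THF, −78 to 0 °C) would give the racemic propargylic alcohol 5-(benzyloxy)-2-[1-hydroxy-3-(4-methoxyphenyl)prop-2-yn-1-yl]-3,4-dimethoxyphenol F2.
- Oxidation with MnO2 in CH2Cl2 leads to ynone 13, here isolated, and Et2NH in EtOH closes it through the enaminone in the 6-endo sense.
- The fallback rejoins the route at 14.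

**Step 4.** The electron-rich para-alkoxyphenol may be oxidised to a quinone instead of brominated, or bromination may stray to C5 beside the benzyloxy group. The fallback sets out from 6 and avoids halogenation:
- Isopropyl isocyanate with Et3N would give 4-(benzyloxy)-2,3-dimethoxyphenyl N-isopropylcarbamate F3.
- In-flask N-silylation (TBSOTf, TMEDA), carbamate-directed ortho-lithiation (n-BuLi, TMEDA, −78 °C) and TMSCl quench would give 4-(benzyloxy)-2,3-dimethoxy-6-(trimethylsilyl)phenyl N-isopropylcarbamate F4; C6 is the only free position ortho to the carbamate.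
- Cleavage with DBU and Et2NH in MeCN and triflation of the phenoxide with PhNTf2 in the same flask follow.
- The fallback rejoins the route at 10, bypassing 7, 8 and 9.

**Step 8.** Lithiation at C3 may be incomplete, the amide base may add to C2 and open ring C, or metalation may occur at C8 between two oxygens. The fallback sets out from 14 and oxidises the C2=C3 bond directly:
- Dimethyldioxirane in acetone–CH2Cl2 at 0 °C would give the racemic, cis-fused 7-(benzyloxy)-2,3-epoxy-5,6-dimethoxy-2-(4-methoxyphenyl)chroman-4-one F5.
- Catalytic p-TsOH opens the epoxide at C2 with loss of the C3 proton to the flavonol.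
- The fallback rejoins the route at 16.

**Step 12.** Reductive loss of iodine may return the C8–H compound, or methoxide may attack C2 and open the pyranone at 110 °C. The fallback sets out from 18 and brings in the C8 oxygen through a formyl group:
- Duff formylation (hexamethylenetetramine, AcOH, 100 °C, then aq. HCl) at the only free ortho position would give 7-hydroxy-3,5,6-trimethoxy-2-(4-methoxyphenyl)-4-oxo-4H-chromene-8-carbaldehyde F6.
- MOMCl and i-Pr2NEt would give 3,5,6-trimethoxy-7-(methoxymethoxy)-2-(4-methoxyphenyl)-4-oxo-4H-chromene-8-carbaldehyde F7.
- Baeyer–Villiger oxidation with mCPBA and methanolysis of the formate would give 8-hydroxy-3,5,6-trimethoxy-7-(methoxymethoxy)-2-(4-methoxyphenyl)-4H-chromen-4-one F8.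
- MeI and K2CO3 would give 3,5,6,8-tetramethoxy-7-(methoxymethoxy)-2-(4-methoxyphenyl)-4H-chromen-4-one F9.
- HCl in MeOH at rt removes the acetal; the fallback rejoins the route at 20.

## Further compounds

F1 | step 7 | 4-(benzyloxy)-6-hydroxy-2,3-dimethoxybenzaldehyde | COc1c(C=O)c(O)cc(OCc2ccccc2)c1OC
F2 | step 7 | 5-(benzyloxy)-2-[1-hydroxy-3-(4-methoxyphenyl)prop-2-yn-1-yl]-3,4-dimethoxyphenol (racemic) | COc1ccc(C#CC(O)c2c(O)cc(OCc3ccccc3)c(OC)c2OC)cc1
F3 | step 4 | 4-(benzyloxy)-2,3-dimethoxyphenyl N-isopropylcarbamate | COc1c(OC(=O)NC(C)C)ccc(OCc2ccccc2)c1OC
F4 | step 4 | 4-(benzyloxy)-2,3-dimethoxy-6-(trimethylsilyl)phenyl N-isopropylcarbamate | COc1c(OC(=O)NC(C)C)c([Si](C)(C)C)cc(OCc2ccccc2)c1OC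
F5 | step 8 | 7-(benzyloxy)-2,3-epoxy-5,6-dimethoxy-2-(4-methoxyphenyl)chroman-4-one (racemic, cis-fused) | COc1ccc(cc1)C12OC1C(=O)c1c(OC)c(OC)c(OCc3ccccc3)cc1O2
F6 | step 12 | 7-hydroxy-3,5,6-trimethoxy-2-(4-methoxyphenyl)-4-oxo-4H-chromene-8-carbaldehyde | COc1ccc(-c2oc3c(C=O)c(O)c(OC)c(OC)c3c(=O)c2OC)cc1
F7 | step 12 | 3,5,6-trimethoxy-7-(methoxymethoxy)-2-(4-methoxyphenyl)-4-oxo-4H-chromene-8-carbaldehyde | COCOc1c(C=O)c2oc(-c3ccc(OC)cc3)c(OC)c(=O)c2c(OC)c1OC
F8 | step 12 | 8-hydroxy-3,5,6-trimethoxy-7-(methoxymethoxy)-2-(4-methoxyphenyl)-4H-chromen-4-one | COCOc1c(O)c2oc(-c3ccc(OC)cc3)c(OC)c(=O)c2c(OC)c1OC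
F9 | step 12 | 3,5,6,8-tetramethoxy-7-(methoxymethoxy)-2-(4-methoxyphenyl)-4H-chromen-4-one | COCOc1c(OC)c2oc(-c3ccc(OC)cc3)c(OC)c(=O)c2c(OC)c1OC
A1 | alternative 1 | 2-methoxy-3-(4-methoxyphenyl)-1-[2,3,5-trimethoxy-4,6-bis(methoxymethoxy)phenyl]propane-1,3-dione | COCOc1c(C(=O)C(OC)C(=O)c2ccc(OC)cc2)c(OC)c(OC)c(OCOC)c1OC
A2 | alternative 1 | 1-iodo-2,3,5-trimethoxy-4,6-bis(methoxymethoxy)benzene | COCOc1c(I)c(OC)c(OC)c(OCOC)c1OC
A3 | alternative 1 | 2-methoxy-1-(4-methoxyphenyl)ethanone | COCC(=O)c1ccc(OC)cc1
A4 | alternative 2 | 7-tert-butoxy-8-hydroxy-3,5,6-trimethoxy-2-(4-methoxyphenyl)-4H-chromen-4-one | COc1ccc(-c2oc3c(O)c(OC(C)(C)C)c(OC)c(OC)c3c(=O)c2OC)cc1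
A5 | alternative 2 | 2-tert-butoxy-3,4-dimethoxy-4-[5-methoxy-6-(4-methoxyphenyl)-4-oxo-4H-pyran-3-yl]cyclobut-2-en-1-one (racemic) | COc1ccc(-c2occ(C3(OC)C(OC)=C(OC(C)(C)C)C3=O)c(=O)c2OC)cc1
A6 | alternative 3 | 7-(benzyloxy)-3,5,6,8-tetramethoxy-2-(4-methoxyphenyl)-4H-chromen-4-one | COc1ccc(-c2oc3c(OC)c(OCc4ccccc4)c(OC)c(OC)c3c(=O)c2OC)cc1
A7 | alternative 3 | 4-(benzyloxy)-2-bromo-3,5,6-trimethoxybenzoyl chloride | COc1c(Br)c(C(Cl)=O)c(OC)c(OC)c1OCc1ccccc1
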